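**Plan**

- Retrosynthesis, in this order: the C7'=C8' bond of the dienyl chain (Horner–Wadsworth–Emmons); the C2–C3 bond of the γ-lactone (carbenoid C–H insertion of a diazoacetate carried by the C4 oxygen); the O–C3 bond of the 1,2-dioxane (peroxide anion on a C3 electrophile); the C6–OO bond (radical hydroperoxysilylation of a 1,1-disubstituted alkene); the C5–C6 bond (alkenyl-copper opening of a 2-methylglycidyl unit).
- Forward: the chain fragment is joined to the C3–C5 fragment, the 1,2-dioxane ring is closed, the γ-lactone ring is fused onto it in the key step, and the phenyldiene is attached last.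
- Enabling feature: in the 4,6-dimethyl-1,2-dioxan-4-yl diazoacetate the C3–H bonds lie α to a ring peroxide oxygen and 1,5 to the carbenoid carbon. In the favoured chair of the 1,2-dioxane the axial C4 ester oxygen is gauche to the equatorial C3–H and anti to the axial one, so the five-membered lactone should close cis.
- Stereochemistry: C4 comes from (S)-2-methylglycidol and its C–O bond is never broken. C3 is set by C4 through the cis ring fusion in the key step. C6 arises without facial control, and the (6S) epimer is isolated after ring closure. The diene geometry comes from the E-phosphonate and the E-selective olefination.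

Key step: step 8

Remark: no reagent is known to tell methyl from n-alkyl in the oxygen capture that creates C6, so both C6 epimers are accepted in step 4 and the wanted one is isolated in step 5. Locants follow the lactone numbering (C1 carbonyl, C2 lactone CH2, C3 peroxide CH, C4 ring-fusion carbon, C5 ring CH2, C6 quaternary peroxide carbon).

**Route**

Step 1
Reactants: 1 tert-butyl[(6-bromohexyl)oxy]dimethylsilane; 2 2,3-dibromoprop-1-ene
Product: 4 tert-butyl[(8-bromonon-8-en-1-yl)oxy]dimethylsilane, via Grignard reagent 3 (not isolated)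
Conditions: Mg, THF, 40 °C; then 2, CuI (5 mol%), THF, −20 °C → rt
Reagents that add atoms: none
Why: Copper-catalysed allylic substitution of the alkylmagnesium bromide on the allylic bromide should give the 2-bromo-1-alkene (direct and allylic-shift attack give the same product), with the vinylic bromide and the silyl ether untouched.

Step 2
Reactants: 5 [(2S)-2-methyloxiran-2-yl]methanol
Product: 6 [(2R)-2-methyloxiran-2-yl]methyl 4-methylbenzenesulfonate
Conditions: TsCl, Et3N, DMAP (cat.), CH2Cl2, 0 °C
Reagents that add atoms: 4-methylbenzenesulfonyl chloride, Cc1ccc(cc1)S(=O)(=O)Cl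
Why: Sulfonylation of the primary alcohol leaves the quaternary stereocentre untouched; the descriptor changes only because the CIP priorities change.

Step 3
Reactants: 4 tert-butyl[(8-bromonon-8-en-1-yl)oxy]dimethylsilane; 6 [(2R)-2-methyloxiran-2-yl]methyl 4-methylbenzenesulfonate
Product: 8 (2R)-11-[(tert-butyldimethylsilyl)oxy]-2-hydroxy-2-methyl-4-methylideneundecyl 4-methylbenzenesulfonate, via alkenyl Grignard reagent 7 (not isolated)
Conditions: Mg, THF, reflux; then 6, CuI (10 mol%), THF, −30 → 0 °C; aq. NH4Cl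
Reagents that add atoms: none
Why: Copper-catalysed SN2 opening of the 2,2-disubstituted epoxide at its CH2 forms the C5–C6 bond without breaking the C4–O bond (configuration retained), while the tosylate on the neopentyl-type carbon should survive.

Step 4
Reactants: 8 (2R)-11-[(tert-butyldimethylsilyl)oxy]-2-hydroxy-2-methyl-4-methylideneundecyl 4-methylbenzenesulfonate
Product: 9 (2R)-11-[(tert-butyldimethylsilyl)oxy]-2-hydroxy-2,4-dimethyl-4-[(triethylsilyl)peroxy]undecyl 4-methylbenzenesulfonate (both epimers at the peroxide carbon)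
Conditions: Co(thd)2 (thd = 2,2,6,6-tetramethylheptane-3,5-dionate, 10 mol%), O2 (1 atm), Et3SiH, ClCH2CH2Cl, rt
Reagents that add atoms: dioxygen, O=O; triethylsilane, CC[SiH](CC)CC
Why: Mukaiyama–Isayama hydroperoxysilylation (hydrogen-atom transfer from a cobalt hydride to the alkene CH2, capture of the tertiary radical by O2, silylation) places the peroxide at C6 with Markovnikov selectivity, but without facial control, so both C6 epimers are expected.

Step 5
Reactants: 9 (2R)-11-[(tert-butyldimethylsilyl)oxy]-2-hydroxy-2,4-dimethyl-4-[(triethylsilyl)peroxy]undecyl 4-methylbenzenesulfonate (both epimers at the peroxide carbon)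
Product: 12 (4R,6S)-6-{7-[(tert-butyldimethylsilyl)oxy]heptyl}-4,6-dimethyl-1,2-dioxan-4-ol, via hydroperoxide 10 (not isolated), via epoxy hydroperoxide 11 (not isolated)
Conditions: K2CO3, MeOH, 0 °C → rt; chromatography
Reagents that add atoms: none
Why: Methanolysis of the Si–OO bond frees the hydroperoxide, the tertiary alkoxide closes the epoxide, and the peroxide anion opens it at the unhindered CH2 to give the six-membered ring (attack at the fully substituted carbon, which would give a dioxolane, should be disfavoured), C4 being untouched; the (4R,6R) epimer that arises from the other epimer of 9 is removed by chromatography.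

Step 6
Reactants: 12 (4R,6S)-6-{7-[(tert-butyldimethylsilyl)oxy]heptyl}-4,6-dimethyl-1,2-dioxan-4-ol
Product: 13 (4R,6S)-6-{7-[(tert-butyldimethylsilyl)oxy]heptyl}-4,6-dimethyl-1,2-dioxan-4-yl bromoacetate
Conditions: BrCH2COBr, pyridine, CH2Cl2, 0 °C → rt
Reagents that add atoms: bromoacetyl bromide, BrCC(=O)Br
Why: The reactive acid bromide should acylate even the tertiary alcohol, and the dialkyl peroxide is inert to acylating agents.

Step 7
Reactants: 13 (4R,6S)-6-{7-[(tert-butyldimethylsilyl)oxy]heptyl}-4,6-dimethyl-1,2-dioxan-4-yl bromoacetate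
Product: 14 (4R,6S)-6-{7-[(tert-butyldimethylsilyl)oxy]heptyl}-4,6-dimethyl-1,2-dioxan-4-yl diazoacetate
Conditions: TsNHNHTs, DBU, THF, 0 °C
Reagents that add atoms: N,N'-bis(4-methylbenzenesulfonyl)hydrazine, Cc1ccc(cc1)S(=O)(=O)NNS(=O)(=O)c1ccc(C)cc1
Why: Alkylation of the ditosylhydrazine by the bromoacetate followed by double elimination of sulfinate is the standard mild route to diazoacetates of hindered alcohols, run cold and briefly to spare the base-sensitive O–O–CH2 unit.

Step 8
Reactants: 14 (4R,6S)-6-{7-[(tert-butyldimethylsilyl)oxy]heptyl}-4,6-dimethyl-1,2-dioxan-4-yl diazoacetate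
Product: 15 (3S,4aR,7aR)-3-{7-[(tert-butyldimethylsilyl)oxy]heptyl}-3,4a-dimethyltetrahydro-3H-furo[3,2-c][1,2]dioxin-6(4H)-one
Conditions: Rh2(NHCOCH3)4 (dirhodium tetraacetamidate, 1 mol%), CH2Cl2, 40 °C, slow addition of 14
Reagents that add atoms: none
Why: Proposed new method: the diazoacetate loses N2 at the dirhodium centre (divalent rhodium) to give an electrophilic carbenoid at C2, which inserts in a concerted, hydride-transfer-like three-centre step into the C3–H bond that lies 1,5 to it and α to the peroxide oxygen, whose lone pair stabilises the partial positive charge at C3. The closest known reaction type is the dirhodium carboxamidate-catalysed formation of γ-lactones from diazoacetates of cyclic ethers and cycloalkanols by insertion into a C–H bond next to an ether oxygen, which has not been shown for a C–H bond next to a peroxide oxygen. The γ-lactone ring closes by this 1,5-insertion through a five-membered transition state onto the chair 1,2-dioxane. The new stereocentre C3 is controlled by C4: in the favoured chair (both methyl groups equatorial, ester oxygen and chain axial) only the equatorial C3–H syn to the axial ester oxygen is within reach, and insertion with retention there gives the cis ring fusion. The step needs site selectivity over the equatorial C5–H and the C4 methyl C–H bonds (also 1,5) and chemoselectivity over attack on the peroxide oxygens. C3–H is the only bond activated by an α-oxygen, C5–H is flanked by two quaternary carbons and deactivated by two β-oxygens, the methyl C–H is primary, the electron-rich carboxamidate ligands make the carbenoid discriminating, the peroxide oxygens are poor Lewis bases, and slow addition suppresses carbene dimerisation.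

Step 9
Reactants: 15 (3S,4aR,7aR)-3-{7-[(tert-butyldimethylsilyl)oxy]heptyl}-3,4a-dimethyltetrahydro-3H-furo[3,2-c][1,2]dioxin-6(4H)-one
Product: 16 (3S,4aR,7aR)-3-(7-hydroxyheptyl)-3,4a-dimethyltetrahydro-3H-furo[3,2-c][1,2]dioxin-6(4H)-one
Conditions: HF·pyridine, pyridine, THF, 0 °C → rt
Reagents that add atoms: none
Why: Acidic fluoride cleaves the primary silyl ether without the basic conditions that could trigger retro-oxa-Michael opening of the β-peroxy lactone.

Step 10
Reactants: 16 (3S,4aR,7aR)-3-(7-hydroxyheptyl)-3,4a-dimethyltetrahydro-3H-furo[3,2-c][1,2]dioxin-6(4H)-one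
Product: 17 7-[(3S,4aR,7aR)-3,4a-dimethyl-6-oxohexahydro-3H-furo[3,2-c][1,2]dioxin-3-yl]heptanal
Conditions: Dess–Martin periodinane, CH2Cl2, rt
Reagents that add atoms: none
Why: Dess–Martin oxidation converts the primary alcohol into the aldehyde under neutral conditions that leave peroxide and lactone intact.

Step 11
Reactants: 17 7-[(3S,4aR,7aR)-3,4a-dimethyl-6-oxohexahydro-3H-furo[3,2-c][1,2]dioxin-3-yl]heptanal; 18 diethyl [(2E)-3-phenylprop-2-en-1-yl]phosphonate
Product: 20 plakortolide Q, (3S,4aR,7aR)-3,4a-dimethyl-3-[(7E,9E)-10-phenyldeca-7,9-dien-1-yl]tetrahydro-3H-furo[3,2-c][1,2]dioxin-6(4H)-one, via phosphonate anion 19 (not isolated)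
Conditions: 18, NaN(SiMe3)2, THF, −78 °C; then 17, −78 °C → rt
Reagents that add atoms: none
Why: Horner–Wadsworth–Emmons olefination with the preformed, weakly basic allylic phosphonate anion should give the new alkene E under thermodynamic control of the elimination, the styryl E geometry being carried in from 18, and should spare the lactone.

**Compound list**

1 | tert-butyl[(6-bromohexyl)oxy]dimethylsilane | CC(C)(C)[Si](C)(C)OCCCCCCBr | starting material
2 | 2,3-dibromoprop-1-ene | C=C(Br)CBr | starting material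
3 | {6-[(tert-butyldimethylsilyl)oxy]hexyl}magnesium bromide | CC(C)(C)[Si](C)(C)OCCCCCC[Mg]Br | intermediate (not isolated)
4 | tert-butyl[(8-bromonon-8-en-1-yl)oxy]dimethylsilane | C=C(Br)CCCCCCCO[Si](C)(C)C(C)(C)C | intermediate
5 | [(2S)-2-methyloxiran-2-yl]methanol, (S)-2-methylglycidol | OC[C@@]1(C)CO1 | starting material
6 | [(2R)-2-methyloxiran-2-yl]methyl 4-methylbenzenesulfonate | Cc1ccc(cc1)S(=O)(=O)OC[C@@]1(C)CO1 | intermediate
7 | {9-[(tert-butyldimethylsilyl)oxy]non-1-en-2-yl}magnesium bromide | C=C([Mg]Br)CCCCCCCO[Si](C)(C)C(C)(C)C | intermediate (not isolated)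
8 | (2R)-11-[(tert-butyldimethylsilyl)oxy]-2-hydroxy-2-methyl-4-methylideneundecyl 4-methylbenzenesulfonate | C=C(CCCCCCCO[Si](C)(C)C(C)(C)C)C[C@@](C)(O)COS(=O)(=O)c1ccc(C)cc1 | intermediate
9 | (2R)-11-[(tert-butyldimethylsilyl)oxy]-2-hydroxy-2,4-dimethyl-4-[(triethylsilyl)peroxy]undecyl 4-methylbenzenesulfonate, both epimers at the peroxide carbon | CC(CCCCCCCO[Si](C)(C)C(C)(C)C)(OO[Si](CC)(CC)CC)C[C@@](C)(O)COS(=O)(=O)c1ccc(C)cc1 | intermediate
10 | (2R)-11-[(tert-butyldimethylsilyl)oxy]-4-hydroperoxy-2-hydroxy-2,4-dimethylundecyl 4-methylbenzenesulfonate, both epimers at the peroxide carbon | CC(CCCCCCCO[Si](C)(C)C(C)(C)C)(OO)C[C@@](C)(O)COS(=O)(=O)c1ccc(C)cc1 | intermediate (not isolated)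
11 | tert-butyl({8-hydroperoxy-8-methyl-9-[(2R)-2-methyloxiran-2-yl]nonyl}oxy)dimethylsilane, both epimers at the peroxide carbon | CC(CCCCCCCO[Si](C)(C)C(C)(C)C)(OO)C[C@]1(C)CO1 | intermediate (not isolated)
12 | (4R,6S)-6-{7-[(tert-butyldimethylsilyl)oxy]heptyl}-4,6-dimethyl-1,2-dioxan-4-ol | C[C@]1(CCCCCCCO[Si](C)(C)C(C)(C)C)C[C@@](C)(O)COO1 | intermediate
13 | (4R,6S)-6-{7-[(tert-butyldimethylsilyl)oxy]heptyl}-4,6-dimethyl-1,2-dioxan-4-yl bromoacetate | C[C@]1(CCCCCCCO[Si](C)(C)C(C)(C)C)C[C@@](C)(OC(=O)CBr)COO1 | intermediate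
14 | (4R,6S)-6-{7-[(tert-butyldimethylsilyl)oxy]heptyl}-4,6-dimethyl-1,2-dioxan-4-yl diazoacetate | C[C@]1(CCCCCCCO[Si](C)(C)C(C)(C)C)C[C@@](C)(OC(=O)C=[N+]=[N-])COO1 | intermediate
15 | (3S,4aR,7aR)-3-{7-[(tert-butyldimethylsilyl)oxy]heptyl}-3,4a-dimethyltetrahydro-3H-furo[3,2-c][1,2]dioxin-6(4H)-one (cis-fused γ-lactone on the 1,2-dioxane) | C[C@]1(CCCCCCCO[Si](C)(C)C(C)(C)C)C[C@@]2(C)OC(=O)C[C@H]2OO1 | intermediate
16 | (3S,4aR,7aR)-3-(7-hydroxyheptyl)-3,4a-dimethyltetrahydro-3H-furo[3,2-c][1,2]dioxin-6(4H)-one | C[C@]1(CCCCCCCO)C[C@@]2(C)OC(=O)C[C@H]2OO1 | intermediate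
17 | 7-[(3S,4aR,7aR)-3,4a-dimethyl-6-oxohexahydro-3H-furo[3,2-c][1,2]dioxin-3-yl]heptanal | C[C@]1(CCCCCCC=O)C[C@@]2(C)OC(=O)C[C@H]2OO1 | intermediate
18 | diethyl [(2E)-3-phenylprop-2-en-1-yl]phosphonate | CCOP(=O)(OCC)C/C=C/c1ccccc1 | starting material
19 | sodium salt of the α-carbanion of 18 | [Na+].CCOP(=O)(OCC)[CH-]/C=C/c1ccccc1 | intermediate (not isolated)
20 | plakortolide Q, (3S,4aR,7aR)-3,4a-dimethyl-3-[(7E,9E)-10-phenyldeca-7,9-dien-1-yl]tetrahydro-3H-furo[3,2-c][1,2]dioxin-6(4H)-one | C[C@]1(CCCCCC/C=C/C=C/c2ccccc2)C[C@@]2(C)OC(=O)C[C@H]2OO1 | target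

**Count**

Total steps: 11. Longest linear sequence: 10 steps (1 → 4 → 8 → 9 → 12 → 13 → 14 → 15 → 16 → 17 → 20; the branch from 5 through 6 is equally long).

**Steps most likely to fail**

Step 8 (labelled step). The carbenoid may be diverted to the peroxide oxygens (ylide formation, O–O cleavage), to the C5–H or methyl C–H bonds, or to dimerisation, so that the lactone does not close. The fallback uses known chemistry and closes the peroxide ring onto a preformed butenolide instead. It sets out from 8 and comes back at 15. K2CO3 in MeOH closes 8 to tert-butyldimethyl[(8-{[(2R)-2-methyloxiran-2-yl]methyl}non-8-en-1-yl)oxy]silane F1. The dianion of (phenylsulfanyl)acetic acid (2 LiN(iPr)2, THF) opens F1 at its CH2, and acidic work-up lactonises to (5R)-5-(2-{7-[(tert-butyldimethylsilyl)oxy]heptyl}prop-2-en-1-yl)-5-methyl-3-(phenylsulfanyl)oxolan-2-one F2. NaIO4 in aqueous MeOH gives the sulfoxide (5R)-5-(2-{7-[(tert-butyldimethylsilyl)oxy]heptyl}prop-2-en-1-yl)-5-methyl-3-(phenylsulfinyl)oxolan-2-one F3, which on heating in toluene should eliminate to the butenolide (5R)-5-(2-{7-[(tert-butyldimethylsilyl)oxy]heptyl}prop-2-en-1-yl)-5-methylfuran-2(5H)-one F4. Mukaiyama–Isayama hydroperoxysilylation (Co(thd)2, O2, Et3SiH), expected to favour the electron-rich 1,1-disubstituted alkene over the butenolide, gives (5R)-5-{9-[(tert-butyldimethylsilyl)oxy]-2-methyl-2-[(triethylsilyl)peroxy]nonyl}-5-methylfuran-2(5H)-one F5 as both C6 epimers. K2CO3 in MeOH frees the hydroperoxide (5R)-5-{9-[(tert-butyldimethylsilyl)oxy]-2-hydroperoxy-2-methylnonyl}-5-methylfuran-2(5H)-one F6, and Et2NH in CF3CH2OH should make it add to C3 of the butenolide (oxa-Michael, cis fusion enforced by the tether). After removal of the C6 epimer the route is rejoined at 15.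

Step 4. Oxygen capture by the planar tertiary radical has no facial preference, so half of the material is expected to carry the wrong C6 configuration. The fallback builds C6 by C–C bond formation on a cyclic peroxyketal, where C4 can direct the attack. It sets out from 6 and comes back at 12. Copper-catalysed opening of 6 with isopropenylmagnesium bromide (CuI cat., THF) gives (2R)-2-hydroxy-2,4-dimethylpent-4-en-1-yl 4-methylbenzenesulfonate F7, which K2CO3 in MeOH closes to (2R)-2-methyl-2-(2-methylprop-2-en-1-yl)oxirane F8. Ozonolysis in CH2Cl2/MeOH at −78 °C traps the ketone carbonyl oxide as (2R)-2-(2-hydroperoxy-2-methoxypropyl)-2-methyloxirane F9. Et2NH in CF3CH2OH closes the ring to (4R)-6-methoxy-4,6-dimethyl-1,2-dioxan-4-ol F10, and 1-(trimethylsilyl)imidazole gives {[(4R)-6-methoxy-4,6-dimethyl-1,2-dioxan-4-yl]oxy}trimethylsilane F11. Allyltrimethylsilane with SnCl4 in CH2Cl2 at −78 °C (Hosomi–Sakurai reaction of the peroxycarbenium ion) should give trimethyl{[(4R,6S)-4,6-dimethyl-6-(prop-2-en-1-yl)-1,2-dioxan-4-yl]oxy}silane F12; the half-chair cation is expected to keep the C4 silyloxy group pseudoaxial and the C4 methyl pseudoequatorial, and to take the nucleophile on the face cis to the oxygen, by analogy with 3-alkoxy six-membered oxocarbenium ions. Cross-metathesis with tert-butyl(hex-5-en-1-yloxy)dimethylsilane (second-generation Grubbs catalyst) gives (4R,6S)-6-{7-[(tert-butyldimethylsilyl)oxy]hept-2-en-1-yl}-4,6-dimethyl-4-[(trimethylsilyl)oxy]-1,2-dioxane F13. Diimide (2-nitrobenzenesulfonyl hydrazide, Et3N) saturates it to (4R,6S)-6-{7-[(tert-butyldimethylsilyl)oxy]heptyl}-4,6-dimethyl-4-[(trimethylsilyl)oxy]-1,2-dioxane F14, and K2CO3 in MeOH removes the tertiary trimethylsilyl ether and returns 12.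

Step 5. The peroxide anion may attack the epoxide in the five-membered (exo) mode at the fully substituted carbon instead of the six-membered mode at CH2, giving a 1,2-dioxolane. The fallback reverses the roles of the two ends. It sets out from 8 and comes back at 12. Perhydrolysis with 50% H2O2 and KOH in MeOH (intermolecular attack of hydroperoxide anion at the primary carbon) gives (2R)-11-[(tert-butyldimethylsilyl)oxy]-1-hydroperoxy-2-methyl-4-methylideneundecan-2-ol F15. Cycloperoxymercuration with Hg(OAc)2 in CH2Cl2 closes the six-membered ring at the more substituted alkene carbon and gives (acetato){[(4R)-6-{7-[(tert-butyldimethylsilyl)oxy]heptyl}-4-hydroxy-4-methyl-1,2-dioxan-6-yl]methyl}mercury F16 as both C6 epimers. Reductive demercuration with NaBH4 in aqueous NaOH turns the CH2Hg group into the C6 methyl, and after chromatographic removal of the (6R) epimer the route is rejoined at 12.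

**Further compounds**

F1 | step 8 | tert-butyldimethyl[(8-{[(2R)-2-methyloxiran-2-yl]methyl}non-8-en-1-yl)oxy]silane | C=C(CCCCCCCO[Si](C)(C)C(C)(C)C)C[C@]1(C)CO1
F2 | step 8 | (5R)-5-(2-{7-[(tert-butyldimethylsilyl)oxy]heptyl}prop-2-en-1-yl)-5-methyl-3-(phenylsulfanyl)oxolan-2-one | C=C(CCCCCCCO[Si](C)(C)C(C)(C)C)C[C@]1(C)CC(Sc2ccccc2)C(=O)O1
F3 | step 8 | (5R)-5-(2-{7-[(tert-butyldimethylsilyl)oxy]heptyl}prop-2-en-1-yl)-5-methyl-3-(phenylsulfinyl)oxolan-2-one | C=C(CCCCCCCO[Si](C)(C)C(C)(C)C)C[C@]1(C)CC(S(=O)c2ccccc2)C(=O)O1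
F4 | step 8 | (5R)-5-(2-{7-[(tert-butyldimethylsilyl)oxy]heptyl}prop-2-en-1-yl)-5-methylfuran-2(5H)-one | C=C(CCCCCCCO[Si](C)(C)C(C)(C)C)C[C@]1(C)C=CC(=O)O1
F5 | step 8 | (5R)-5-{9-[(tert-butyldimethylsilyl)oxy]-2-methyl-2-[(triethylsilyl)peroxy]nonyl}-5-methylfuran-2(5H)-one, both epimers at the peroxide carbon | CC(CCCCCCCO[Si](C)(C)C(C)(C)C)(OO[Si](CC)(CC)CC)C[C@]1(C)C=CC(=O)O1
F6 | step 8 | (5R)-5-{9-[(tert-butyldimethylsilyl)oxy]-2-hydroperoxy-2-methylnonyl}-5-methylfuran-2(5H)-one, both epimers at the peroxide carbon | CC(CCCCCCCO[Si](C)(C)C(C)(C)C)(OO)C[C@]1(C)C=CC(=O)O1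
F7 | step 4 | (2R)-2-hydroxy-2,4-dimethylpent-4-en-1-yl 4-methylbenzenesulfonate | C=C(C)C[C@@](C)(O)COS(=O)(=O)c1ccc(C)cc1
F8 | step 4 | (2R)-2-methyl-2-(2-methylprop-2-en-1-yl)oxirane | C=C(C)C[C@]1(C)CO1
F9 | step 4 | (2R)-2-(2-hydroperoxy-2-methoxypropyl)-2-methyloxirane, both epimers at the ketal carbon | COC(C)(OO)C[C@]1(C)CO1
F10 | step 4 | (4R)-6-methoxy-4,6-dimethyl-1,2-dioxan-4-ol, both epimers at the ketal carbon | COC1(C)C[C@@](C)(O)COO1
F11 | step 4 | {[(4R)-6-methoxy-4,6-dimethyl-1,2-dioxan-4-yl]oxy}trimethylsilane, both epimers at the ketal carbon | COC1(C)C[C@@](C)(O[Si](C)(C)C)COO1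
F12 | step 4 | trimethyl{[(4R,6S)-4,6-dimethyl-6-(prop-2-en-1-yl)-1,2-dioxan-4-yl]oxy}silane | C[C@]1(CC=C)C[C@@](C)(O[Si](C)(C)C)COO1
F13 | step 4 | (4R,6S)-6-{7-[(tert-butyldimethylsilyl)oxy]hept-2-en-1-yl}-4,6-dimethyl-4-[(trimethylsilyl)oxy]-1,2-dioxane, E and Z | C[C@]1(CC=CCCCCO[Si](C)(C)C(C)(C)C)C[C@@](C)(O[Si](C)(C)C)COO1
F14 | step 4 | (4R,6S)-6-{7-[(tert-butyldimethylsilyl)oxy]heptyl}-4,6-dimethyl-4-[(trimethylsilyl)oxy]-1,2-dioxane | C[C@]1(CCCCCCCO[Si](C)(C)C(C)(C)C)C[C@@](C)(O[Si](C)(C)C)COO1
F15 | step 5 | (2R)-11-[(tert-butyldimethylsilyl)oxy]-1-hydroperoxy-2-methyl-4-methylideneundecan-2-ol | C=C(CCCCCCCO[Si](C)(C)C(C)(C)C)C[C@@](C)(O)COO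
F16 | step 5 | (acetato){[(4R)-6-{7-[(tert-butyldimethylsilyl)oxy]heptyl}-4-hydroxy-4-methyl-1,2-dioxan-6-yl]methyl}mercury, both C6 epimers | CC(=O)O[Hg]CC1(CCCCCCCO[Si](C)(C)C(C)(C)C)C[C@@](C)(O)COO1
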